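**Retrosynthetic overview** (benzofuran numbering of the core: O1, C2, C3, C3a, C4–C7, C7a)

1. The 2,3-dihydrofuran ring (O1–C2–C3–C3a–C7a) is closed last, by a Lewis-acid formal (3+2) annulation that forms C3–C3a and O1–C7a between a 3-methoxycyclohexenone and a cis-aryl epoxide, with loss of methanol.
2. Enabling feature: O1–C7a=C3a–C4(OMe) is the bis(enol ether) of a cyclohexane-1,3-dione, so C3a is a dione-type carbon nucleophile and C7a an acetal-level carbon that can exchange its alkoxy group; C3 (benzylic, ortho to the phenol oxygen) and C2 (oxygen-bearing) together are an aryl epoxide.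
3. The fragile cis C6-hydroxy/C7-acyl unit is carried as a cis-fused isoxazoline (temporary ring, nitrile oxide cycloaddition to (R)-5-silyloxycyclohexenone); the silyloxy carbon is a temporary stereocentre that is then oxidised and becomes C4.
4. After the annulation: C4 ketone to methyl dienol ether (O-methylation, deprotonation at C5), desilylation, reductive N–O cleavage to the beta-hydroxy ketone.
5. Order of rings: both arenes and the cyclohexane are bought; isoxazoline (step 5) and epoxide (step 12) are temporary; the dihydrofuran (step 13) is the last ring of the skeleton.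

Key step: step 13

Assumption: the sense of induction of the lithium amide in step 4 and of the manganese salen complex in step 12 is taken from the closest analogues (cis-3,5-disubstituted cyclohexanones; cis-beta-methylstyrene and 2,2-dimethylchromenes), and the mirror-image reagent would be used if either proved opposite.

Step 1
Reactants: 1 3-phenylpropanal
Product: 2 3-phenylpropanal oxime (E/Z mixture)
Conditions: NH2OH·HCl, NaOAc, EtOH/H2O, rt
Reagents that add atoms: hydroxylamine hydrochloride (Cl.NO)
Why: Oxime condensation of an unhindered aldehyde with hydroxylamine is clean, and the E/Z mixture is irrelevant because both isomers give the same nitrile oxide.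

Step 2
Reactants: 3 cis,cis-cyclohexane-1,3,5-triol
Product: 4 all-cis-3,5-bis[(tert-butyldimethylsilyl)oxy]cyclohexan-1-ol
Conditions: TBSCl (2 equiv), imidazole, DMF, 0 °C to rt; mono- and tris-silyl ethers recycled
Reagents that add atoms: tert-butyldimethylsilyl chloride (C[Si](C)(Cl)C(C)(C)C)
Why: Statistical silyl ether formation on three equivalent secondary hydroxyls should give mainly the bis-ether and keeps the all-cis meso arrangement.

Step 3
Reactants: 4 all-cis-3,5-bis[(tert-butyldimethylsilyl)oxy]cyclohexan-1-ol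
Product: 5 cis-3,5-bis[(tert-butyldimethylsilyl)oxy]cyclohexan-1-one
Conditions: Dess–Martin periodinane, CH2Cl2, rt
Reagents that add atoms: none
Why: Dess–Martin oxidation of the remaining secondary alcohol gives the meso ketone under non-basic conditions that do not trigger beta-elimination of the silyloxy groups.

Step 4
Reactants: 5 cis-3,5-bis[(tert-butyldimethylsilyl)oxy]cyclohexan-1-one
Product: 6 (5R)-5-[(tert-butyldimethylsilyl)oxy]cyclohex-2-en-1-one
Conditions: (S,S)-bis(1-phenylethyl)amine, n-BuLi, LiCl, THF, −78 °C, then warming to −20 °C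
Reagents that add atoms: none
Why: Desymmetrising deprotonation of the meso ketone by a chiral lithium amide followed by E1cB loss of silanolate from the chiral enolate leaves one silyloxy stereocentre, whose (R) configuration is fixed by which of the two enantiotopic alpha-methylene groups the base attacks.

Step 5
Reactants: 6 (5R)-5-[(tert-butyldimethylsilyl)oxy]cyclohex-2-en-1-one; 2 3-phenylpropanal oxime
Product: 9 (3aR,6R,7aR)-6-[(tert-butyldimethylsilyl)oxy]-3-(2-phenylethyl)-3a,6,7,7a-tetrahydro-1,2-benzoxazol-4(5H)-one, via hydroximoyl chloride 7 (not isolated), via nitrile oxide 8 (not isolated)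
Conditions: 2, NCS, DMF, rt; then 6, KHCO3, EtOAc, 0 °C to rt (slow generation of the dipole)
Reagents that add atoms: none
Why: Huisgen 1,3-dipolar cycloaddition of the nitrile oxide made in situ is suprafacial and so gives the cis-fused isoxazoline, the dipole carbon bonding to the alpha-carbon as is usual for cyclic enones and the dipole approaching anti to the silyloxy group, which sets both new stereocentres.

Step 6
Reactants: 9 (3aR,6R,7aR)-6-[(tert-butyldimethylsilyl)oxy]-3-(2-phenylethyl)-3a,6,7,7a-tetrahydro-1,2-benzoxazol-4(5H)-one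
Product: 10 (3aR,6R,7aR)-4,4-dimethoxy-3-(2-phenylethyl)-3a,4,5,6,7,7a-hexahydro-1,2-benzoxazol-6-ol
Conditions: HC(OMe)3, MeOH, camphorsulfonic acid (cat), rt
Reagents that add atoms: trimethyl orthoformate (COC(OC)OC)
Why: Acid-catalysed ketalisation with trimethyl orthoformate in methanol protects the ketone as its dimethyl ketal while the same acidic methanol cleaves the secondary silyl ether, and no stereocentre is touched.

Step 7
Reactants: 10 (3aR,6R,7aR)-4,4-dimethoxy-3-(2-phenylethyl)-3a,4,5,6,7,7a-hexahydro-1,2-benzoxazol-6-ol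
Product: 12 (3aR,7aR)-4-methoxy-3-(2-phenylethyl)-7,7a-dihydro-1,2-benzoxazol-6(3aH)-one, via beta-keto ketal 11 (not isolated)
Conditions: Dess–Martin periodinane, CH2Cl2, rt; then pyridinium p-toluenesulfonate (cat), 4 Å MS, rt
Reagents that add atoms: none
Why: Dess–Martin oxidation gives the beta-keto ketal, which loses methanol by acid-catalysed elimination towards the ketone to give the conjugated 3-methoxy-enone with the methoxy group fixed on the carbon next to the ring fusion, the former silyloxy stereocentre being destroyed as planned.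

Step 8
Reactants: 13 methyl 4-hydroxy-3-iodobenzoate
Product: 14 methyl 4-[(tert-butyldimethylsilyl)oxy]-3-iodobenzoate
Conditions: TBSCl, imidazole, DMF, rt
Reagents that add atoms: tert-butyldimethylsilyl chloride (C[Si](C)(Cl)C(C)(C)C)
Why: Silyl ether formation blocks the phenol against benzofuran formation in the alkyne coupling and against participation in the later acid-mediated steps.

Step 9
Reactants: 14 methyl 4-[(tert-butyldimethylsilyl)oxy]-3-iodobenzoate; 15 2-methylbut-3-yn-2-ol
Product: 16 methyl 4-[(tert-butyldimethylsilyl)oxy]-3-(3-hydroxy-3-methylbut-1-yn-1-yl)benzoate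
Conditions: Pd(PPh3)2Cl2 (2 mol %), CuI (4 mol %), Et3N, THF, rt
Reagents that add atoms: none
Why: Sonogashira coupling of an aryl iodide with a terminal propargylic alcohol proceeds at room temperature and tolerates the ester and the aryl silyl ether.

Step 10
Reactants: 16 methyl 4-[(tert-butyldimethylsilyl)oxy]-3-(3-hydroxy-3-methylbut-1-yn-1-yl)benzoate
Product: 17 methyl 4-[(tert-butyldimethylsilyl)oxy]-3-[3-methyl-3-(triethylsilyloxy)but-1-yn-1-yl]benzoate
Conditions: Et3SiOTf, 2,6-lutidine, CH2Cl2, −78 to 0 °C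
Reagents that add atoms: triethylsilyl trifluoromethanesulfonate (CC[Si](CC)(CC)OS(=O)(=O)C(F)(F)F)
Why: A silyl triflate with 2,6-lutidine silylates even a tertiary alcohol, and the triethylsilyl ether later keeps this oxygen from competing with the secondary hydroxyl in the ring closure.

Step 11
Reactants: 17 methyl 4-[(tert-butyldimethylsilyl)oxy]-3-[3-methyl-3-(triethylsilyloxy)but-1-yn-1-yl]benzoate
Product: 18 methyl 4-[(tert-butyldimethylsilyl)oxy]-3-[(1Z)-3-methyl-3-(triethylsilyloxy)but-1-en-1-yl]benzoate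
Conditions: H2 (1 atm), Pd/CaCO3 poisoned with Pb(OAc)2, quinoline, EtOAc, rt
Reagents that add atoms: none
Why: Lindlar semihydrogenation adds hydrogen syn to the alkyne and gives the Z-alkene needed for a cis-epoxide.

Step 12
Reactants: 18 methyl 4-[(tert-butyldimethylsilyl)oxy]-3-[(1Z)-3-methyl-3-(triethylsilyloxy)but-1-en-1-yl]benzoate
Product: 19 methyl 4-[(tert-butyldimethylsilyl)oxy]-3-{(2R,3R)-3-[2-(triethylsilyloxy)propan-2-yl]oxiran-2-yl}benzoate
Conditions: (R,R)-N,N'-bis(3,5-di-tert-butylsalicylidene)-1,2-cyclohexanediaminomanganese chloride (5 mol %), mCPBA, N-methylmorpholine N-oxide, CH2Cl2, −78 °C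
Reagents that add atoms: 3-chloroperoxybenzoic acid (OOC(=O)c1cccc(Cl)c1)
Why: Jacobsen–Katsuki epoxidation with the trivalent manganese salen complex is at its best with cis-disubstituted aryl alkenes that carry a tertiary allylic carbon (2,2-dimethylchromene type), and the (R,R)-catalyst should deliver oxygen to the face that gives the (2R,3R)-cis-epoxide, setting both stereocentres by catalyst control.

Step 13
Reactants: 12 (3aR,7aR)-4-methoxy-3-(2-phenylethyl)-7,7a-dihydro-1,2-benzoxazol-6(3aH)-one; 19 methyl 4-[(tert-butyldimethylsilyl)oxy]-3-{(2R,3R)-3-[2-(triethylsilyloxy)propan-2-yl]oxiran-2-yl}benzoate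
Product: 21 isoxazoline-fused (2R,3R,6R,7R)-3-aryl-2-[2-(triethylsilyloxy)propan-2-yl]-2,3,6,7-tetrahydro-1-benzofuran-4(5H)-one (aryl = 2-(tert-butyldimethylsilyloxy)-5-(methoxycarbonyl)phenyl; 3-(2-phenylethyl)-4,5-dihydroisoxazole cis-fused through O on C6 and C on C7), via ring-opened alcohol 20 (not isolated)
Conditions: Sc(OTf)3 (10 mol %), 4 Å MS, CH2Cl2, −40 to 0 °C, then rt
Reagents that add atoms: none
Why: Proposed new method: Sc(OTf)3 activates the epoxide of 19, and the enol-ether alpha-carbon of 12 (the future C3a, the only carbon nucleophile of the beta-methoxy enone) opens it at the benzylic carbon in a borderline SN2, Friedel–Crafts-type substitution to give 20, whose freed C2 hydroxyl then adds to the methoxy-bearing carbon (the future C7a) and expels methanol, so that the sequence is a formal (3+2) annulation. The closest known reactions are the stereoinvertive Lewis-acid opening of aryl epoxides by indoles and enols, the benzylation of 1,3-dicarbonyl enols by benzylic electrophiles, and the acid-catalysed alkoxy exchange of 3-alkoxy-enones. The dihydrofuran is closed by a 5-exo-trig addition of oxygen to the enol-ether carbon followed by elimination, and it is the last ring of the skeleton. C3 is set by inversion at the benzylic epoxide carbon and C2 keeps its C–O bond and configuration, so the cis-(2R,3R)-epoxide maps onto the trans-(2R,3R)-dihydrofuran; a competing SN1 channel, in which the epoxide oxygen first binds C7a and the tethered benzylic cation is captured by C3a anti to the bulky C2 substituent, should converge on the same trans isomer. The step needs benzylic rather than C2 attack (C2 is shielded by the adjacent quaternary carbon), the ring oxygen on C7a and not on C4 (only the methoxy carbon is at acetal level and can lose methanol while the product stays a conjugated vinylogous ester), and a five- rather than six-membered ether (the tertiary hydroxyl is silylated).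

Step 14
Reactants: 21 isoxazoline-fused tetrahydrobenzofuran-4(5H)-one from step 13
Product: 23 isoxazoline-fused (2R,3R,6R,7R)-3-aryl-4-methoxy-2-[2-(triethylsilyloxy)propan-2-yl]-2,3,6,7-tetrahydro-1-benzofuran (aryl and isoxazoline as in 21), via O-methyl oxocarbenium salt 22 (not isolated)
Conditions: Me3OBF4, 1,8-bis(dimethylamino)naphthalene, 4 Å MS, CH2Cl2, 0 °C to rt
Reagents that add atoms: trimethyloxonium tetrafluoroborate (C[O+](C)C.F[B-](F)(F)F)
Why: Proposed new method: the carbonyl oxygen of the vinylogous ester is its most nucleophilic site and should be methylated by the oxonium salt to the 1,3-dioxyallyl cation, which the hindered base deprotonates at the unhindered C5 methylene rather than at the tertiary ring-fusion C7–H to give the cross-conjugated bis(enol ether), the closest known reactions being O-alkylation of vinylogous esters and amides with trialkyloxonium salts and the deprotonation of oxocarbenium ions by hindered amines to enol ethers.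

Step 15
Reactants: 23 isoxazoline-fused 4-methoxy-tetrahydrobenzofuran from step 14
Product: 24 methyl 4-hydroxy-3-[(2R,3R,6R,7R)-2-(2-hydroxypropan-2-yl)-4-methoxy-2,3,6,7-tetrahydro-1-benzofuran-3-yl]benzoate with the 3-(2-phenylethyl)-4,5-dihydroisoxazole still cis-fused across C6 (O) and C7 (C)
Conditions: Bu4NF, AcOH (1:1), THF, 0 °C to rt
Reagents that add atoms: none
Why: Fluoride buffered with acetic acid cleaves the aryl and the tertiary silyl ethers (silyl ether cleavage) without the strong acid or base that would aromatise the dienol ether by loss of the C6 oxygen.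

Step 16
Reactants: 24 desilylated isoxazoline from step 15
Product: 26 methyl 4-hydroxy-3-[(2R,3R,6R,7R)-6-hydroxy-2-(2-hydroxypropan-2-yl)-4-methoxy-7-(3-phenylpropanoyl)-2,3,6,7-tetrahydro-1-benzofuran-3-yl]benzoate (CNP0080427.3), via beta-hydroxy imine 25 (not isolated)
Conditions: Raney Ni, H2 (1 atm), B(OH)3, MeOH/H2O (5:1), rt; work-up at pH 7
Reagents that add atoms: water (O)
Why: Hydrogenolysis of the isoxazoline N–O bond over Raney Ni buffered with B(OH)3 gives the beta-hydroxy imine, which is hydrolysed in the same pot to the beta-hydroxy ketone, the cis relationship of C6–OH and C7–acyl being inherited from the cis-fused isoxazoline.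

**Compound list**

1 | 3-phenylpropanal | O=CCCc1ccccc1 | starting material
2 | 3-phenylpropanal oxime (E/Z mixture) | ON=CCCc1ccccc1 | intermediate
3 | cis,cis-cyclohexane-1,3,5-triol (all-cis, meso) | O[C@H]1C[C@@H](O)C[C@@H](O)C1 | starting material
4 | all-cis-3,5-bis[(tert-butyldimethylsilyl)oxy]cyclohexan-1-ol (meso) | O[C@H]1C[C@@H](O[Si](C)(C)C(C)(C)C)C[C@@H](O[Si](C)(C)C(C)(C)C)C1 | intermediate
5 | cis-3,5-bis[(tert-butyldimethylsilyl)oxy]cyclohexan-1-one (meso) | O=C1C[C@@H](O[Si](C)(C)C(C)(C)C)C[C@@H](O[Si](C)(C)C(C)(C)C)C1 | intermediate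
6 | (5R)-5-[(tert-butyldimethylsilyl)oxy]cyclohex-2-en-1-one | O=C1C=CC[C@@H](O[Si](C)(C)C(C)(C)C)C1 | intermediate
7 | N-hydroxy-3-phenylpropanimidoyl chloride (not isolated) | ON=C(Cl)CCc1ccccc1 | intermediate
8 | 3-phenylpropanenitrile oxide (not isolated) | [O-][N+]#CCCc1ccccc1 | intermediate
9 | (3aR,6R,7aR)-6-[(tert-butyldimethylsilyl)oxy]-3-(2-phenylethyl)-3a,6,7,7a-tetrahydro-1,2-benzoxazol-4(5H)-one | O=C1C[C@H](O[Si](C)(C)C(C)(C)C)C[C@H]3ON=C(CCc2ccccc2)[C@H]31 | intermediate
10 | (3aR,6R,7aR)-4,4-dimethoxy-3-(2-phenylethyl)-3a,4,5,6,7,7a-hexahydro-1,2-benzoxazol-6-ol | COC1(OC)C[C@H](O)C[C@H]3ON=C(CCc2ccccc2)[C@H]31 | intermediate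
11 | (3aR,7aR)-4,4-dimethoxy-3-(2-phenylethyl)-3a,4,5,7a-tetrahydro-1,2-benzoxazol-6(7H)-one (not isolated) | COC1(OC)CC(=O)C[C@H]3ON=C(CCc2ccccc2)[C@H]31 | intermediate
12 | (3aR,7aR)-4-methoxy-3-(2-phenylethyl)-7,7a-dihydro-1,2-benzoxazol-6(3aH)-one | COC1=CC(=O)C[C@H]3ON=C(CCc2ccccc2)[C@H]31 | intermediate
13 | methyl 4-hydroxy-3-iodobenzoate | COC(=O)c1ccc(O)c(I)c1 | starting material
14 | methyl 4-[(tert-butyldimethylsilyl)oxy]-3-iodobenzoate | COC(=O)c1ccc(O[Si](C)(C)C(C)(C)C)c(I)c1 | intermediate
15 | 2-methylbut-3-yn-2-ol | CC(C)(O)C#C | starting material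
16 | methyl 4-[(tert-butyldimethylsilyl)oxy]-3-(3-hydroxy-3-methylbut-1-yn-1-yl)benzoate | COC(=O)c1ccc(O[Si](C)(C)C(C)(C)C)c(C#CC(C)(C)O)c1 | intermediate
17 | methyl 4-[(tert-butyldimethylsilyl)oxy]-3-[3-methyl-3-(triethylsilyloxy)but-1-yn-1-yl]benzoate | COC(=O)c1ccc(O[Si](C)(C)C(C)(C)C)c(C#CC(C)(C)O[Si](CC)(CC)CC)c1 | intermediate
18 | methyl 4-[(tert-butyldimethylsilyl)oxy]-3-[(1Z)-3-methyl-3-(triethylsilyloxy)but-1-en-1-yl]benzoate | COC(=O)c1ccc(O[Si](C)(C)C(C)(C)C)c(/C=C\C(C)(C)O[Si](CC)(CC)CC)c1 | intermediate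
19 | methyl 4-[(tert-butyldimethylsilyl)oxy]-3-{(2R,3R)-3-[2-(triethylsilyloxy)propan-2-yl]oxiran-2-yl}benzoate (cis-epoxide) | COC(=O)c1ccc(O[Si](C)(C)C(C)(C)C)c([C@H]2O[C@H]2C(C)(C)O[Si](CC)(CC)CC)c1 | intermediate
20 | (3aR,7aR)-5-{(1R,2R)-1-[2-(tert-butyldimethylsilyloxy)-5-(methoxycarbonyl)phenyl]-2-hydroxy-3-methyl-3-(triethylsilyloxy)butyl}-4-methoxy-3-(2-phenylethyl)-7,7a-dihydro-1,2-benzoxazol-6(3aH)-one (not isolated) | COC1=C([C@@H](c2cc(C(=O)OC)ccc2O[Si](C)(C)C(C)(C)C)[C@@H](O)C(C)(C)O[Si](CC)(CC)CC)C(=O)C[C@H]3ON=C(CCc4ccccc4)[C@H]31 | intermediate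
21 | methyl 4-[(tert-butyldimethylsilyl)oxy]-3-{(2R,3R,6R,7R)-4-oxo-2-[2-(triethylsilyloxy)propan-2-yl]-2,3,4,5,6,7-hexahydro-1-benzofuran-3-yl}benzoate whose C6 and C7 are bridged as a cis-fused 3-(2-phenylethyl)-4,5-dihydroisoxazole (ring O on C6, ring C on C7) | COC(=O)c1ccc(O[Si](C)(C)C(C)(C)C)c([C@@H]2C3=C(O[C@H]2C(C)(C)O[Si](CC)(CC)CC)[C@@H]4C(CCc5ccccc5)=NO[C@@H]4CC3=O)c1 | intermediate
22 | O-methyl oxocarbenium tetrafluoroborate of 21 (4-methoxy cation, not isolated) | COC(=O)c1ccc(O[Si](C)(C)C(C)(C)C)c([C@@H]2C3=C(O[C@H]2C(C)(C)O[Si](CC)(CC)CC)[C@@H]4C(CCc5ccccc5)=NO[C@@H]4CC3=[O+]C)c1.F[B-](F)(F)F | intermediate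
23 | methyl 4-[(tert-butyldimethylsilyl)oxy]-3-{(2R,3R,6R,7R)-4-methoxy-2-[2-(triethylsilyloxy)propan-2-yl]-2,3,6,7-tetrahydro-1-benzofuran-3-yl}benzoate with the same cis-fused isoxazoline across C6 (O) and C7 (C) | COC(=O)c1ccc(O[Si](C)(C)C(C)(C)C)c([C@@H]2C3=C(O[C@H]2C(C)(C)O[Si](CC)(CC)CC)[C@@H]4C(CCc5ccccc5)=NO[C@@H]4C=C3OC)c1 | intermediate
24 | methyl 4-hydroxy-3-[(2R,3R,6R,7R)-2-(2-hydroxypropan-2-yl)-4-methoxy-2,3,6,7-tetrahydro-1-benzofuran-3-yl]benzoate with the same cis-fused isoxazoline across C6 (O) and C7 (C) | COC(=O)c1ccc(O)c([C@@H]2C3=C(O[C@H]2C(C)(C)O)[C@@H]4C(CCc5ccccc5)=NO[C@@H]4C=C3OC)c1 | intermediate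
25 | methyl 4-hydroxy-3-[(2R,3R,6R,7R)-6-hydroxy-2-(2-hydroxypropan-2-yl)-7-(1-imino-3-phenylpropyl)-4-methoxy-2,3,6,7-tetrahydro-1-benzofuran-3-yl]benzoate (not isolated) | COC(=O)c1ccc(O)c([C@@H]2C3=C(O[C@H]2C(C)(C)O)[C@H](C(=N)CCc2ccccc2)[C@H](O)C=C3OC)c1 | intermediate
26 | methyl 4-hydroxy-3-[(2R,3R,6R,7R)-6-hydroxy-2-(2-hydroxypropan-2-yl)-4-methoxy-7-(3-phenylpropanoyl)-2,3,6,7-tetrahydro-1-benzofuran-3-yl]benzoate | COC(=O)c1ccc(O)c([C@@H]2C3=C(O[C@H]2C(C)(C)O)[C@H](C(=O)CCc2ccccc2)[C@H](O)C=C3OC)c1 | target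

**Step count and risks**

Total step count: 16. Longest linear sequence: 10 steps (steps 2–7 and 13–16, from triol 3); the oxime (step 1) and the aryl epoxide (steps 8–12) are side branches.

Step 13 (proposed new method) is the most likely to fail. The Lewis-acid-opened epoxide may undergo a Meinwald-type hydride shift to a benzyl ketone before the weak, hindered carbon nucleophile captures it. The opening may also lose stereospecificity through a free cation, or the acid may open the isoxazoline and aromatise the six-membered ring. The fallback uses known reaction types and sets out from 19 and 12. Acetolysis of 19 at the benzylic carbon (AcOH, 50 °C) should give the acetoxy alcohol methyl 3-[(1S,2R)-1-acetoxy-2-hydroxy-3-methyl-3-(triethylsilyloxy)butyl]-4-[(tert-butyldimethylsilyl)oxy]benzoate F1. Acid-catalysed alkoxy exchange of 12 with the free secondary hydroxyl of F1 (pyridinium p-toluenesulfonate, toluene, 80 °C, 4 Å MS to take up methanol) should give the mixed vinylogous ester F2, in which O1–C7a is already in place. Bi(OTf)3 (5 mol %) in CH2Cl2 at −40 °C then ionises the benzylic acetate, and the tethered enol-ether carbon closes the five-membered ring by an intramolecular Friedel–Crafts-type alkylation, trans to the C2 substituent. The route is rejoined at 21.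

Step 14 (proposed new method) may fail by competing N-methylation of the isoxazoline, by deprotonation of the cation at C7 instead of C5 (isomeric diene, loss of the C7 configuration), or by demethylation of the cation back to 21. The fallback sets out from 21. Ketalisation (HC(OMe)3, MeOH, pyridinium p-toluenesulfonate) should give the C4 dimethyl ketal F3. Ketal-to-enol-ether elimination with Me3SiOTf and iPr2NEt (CH2Cl2, −78 to 0 °C) under amine-buffered conditions then returns to 23.

Step 16 may fail because the boric acid medium promotes loss of water from C6/C7 with aromatisation, or hydrolysis of the methyl dienol ether, or because the diene is hydrogenated over the nickel. The fallback sets out from 23 and changes both the order and the reagent class. The N–O bond is cleaved on the still silylated compound with Mo(CO)6 in MeCN/H2O at 70 °C (neutral, no hydrogen) to give the protected aldol methyl 4-[(tert-butyldimethylsilyl)oxy]-3-{(2R,3R,6R,7R)-6-hydroxy-4-methoxy-7-(3-phenylpropanoyl)-2-[2-(triethylsilyloxy)propan-2-yl]-2,3,6,7-tetrahydro-1-benzofuran-3-yl}benzoate F4. The two silyl ethers are then removed last with Bu4NF/AcOH in THF at 0 °C, which arrives at 26.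

**Further compounds**

F1 | step 13 | methyl 3-[(1S,2R)-1-acetoxy-2-hydroxy-3-methyl-3-(triethylsilyloxy)butyl]-4-[(tert-butyldimethylsilyl)oxy]benzoate | COC(=O)c1ccc(O[Si](C)(C)C(C)(C)C)c([C@H](OC(C)=O)[C@@H](O)C(C)(C)O[Si](CC)(CC)CC)c1
F2 | step 13 | (3aR,7aR)-4-{[(1S,2R)-1-acetoxy-1-[2-(tert-butyldimethylsilyloxy)-5-(methoxycarbonyl)phenyl]-3-methyl-3-(triethylsilyloxy)butan-2-yl]oxy}-3-(2-phenylethyl)-7,7a-dihydro-1,2-benzoxazol-6(3aH)-one | COC(=O)c1ccc(O[Si](C)(C)C(C)(C)C)c([C@H](OC(C)=O)[C@@H](OC2=CC(=O)C[C@H]3ON=C(CCc4ccccc4)[C@H]32)C(C)(C)O[Si](CC)(CC)CC)c1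
F3 | step 14 | C4 dimethyl ketal of 21 (4,4-dimethoxy in place of the 4-oxo group) | COC(=O)c1ccc(O[Si](C)(C)C(C)(C)C)c([C@@H]2C3=C(O[C@H]2C(C)(C)O[Si](CC)(CC)CC)[C@@H]4C(CCc5ccccc5)=NO[C@@H]4CC3(OC)OC)c1
F4 | step 16 | methyl 4-[(tert-butyldimethylsilyl)oxy]-3-{(2R,3R,6R,7R)-6-hydroxy-4-methoxy-7-(3-phenylpropanoyl)-2-[2-(triethylsilyloxy)propan-2-yl]-2,3,6,7-tetrahydro-1-benzofuran-3-yl}benzoate | COC(=O)c1ccc(O[Si](C)(C)C(C)(C)C)c([C@@H]2C3=C(O[C@H]2C(C)(C)O[Si](CC)(CC)CC)[C@H](C(=O)CCc2ccccc2)[C@H](O)C=C3OC)c1
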